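**Plan**

- Ring numbering used below: C1 is the quaternary carbon (OMe, prenyl), C2 the ring C=O, C3 the acyl-bearing carbon, C4 C–OH, C5 the prenyl-bearing carbon, C6 the C–OH next to C1. C1 is flanked by the C2 carbonyl and the oxygen-bearing C6, so moving C2 from C1 to the C6 oxygen gives an isomeric 2-pyrone (ring O, C2 to C6) with C1 as a side-chain CH(OMe)(prenyl) on C6.
- Retrosynthetic cuts, in order: the O4–methyl bond of a protected target; C1–C2 (carbocycle back to pyrone); then in the pyrone O4–Me, C3–acyl, the lactone C2–O bond, C5–C6 and both C–prenyl bonds.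
- Forward: two enolate prenylations give the chain halves, a β-keto ester dianion acylation joins them at C5–C6, and lactonisation closes the pyrone. C3 acylation and O4 methylation complete the racemic precursor; the carbocycle then arises from the pyrone by carbene-catalysed acyl transfer, and one demethylation ends the route.
- Stereochemistry: C1 (S) is the only stereocenter. It is set in the acyl transfer, where a chiral triazolylidene opens the racemic pyrone and the planar C1 enolate common to both enantiomers is acylated on one face.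

Key step: step 7

Remark: which antipode of the aminoindanol-derived triazolium salt leads to the (S) series cannot be predicted with certainty; both are equally available, and the sense of induction is to be established on the first run.
Remark: the enolised triketones 13 and 14 are drawn as one tautomer each.

**Route**

Step 1
Reactants: 1 methyl methoxyacetate; 2 prenyl bromide (1-bromo-3-methylbut-2-ene)
Product: 3 methyl 2-methoxy-5-methylhex-4-enoate (racemic)
Conditions: LiN(iPr)2 (1.05 equiv), THF, −78 °C; then 2, DMPU, −78 to −20 °C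
Reagents that add atoms: none
Why: Alkylation of the lithium enolate of an α-alkoxy ester with a reactive primary allylic bromide (SN2), the low temperature holding back Claisen self-condensation of the enolate.

Step 2
Reactants: 4 methyl acetoacetate; 2 prenyl bromide
Product: 5 methyl 7-methyl-3-oxooct-6-enoate
Conditions: LiN(iPr)2 (2.1 equiv), THF, 0 °C; then 2, 0 °C; 1 M HCl quench
Reagents that add atoms: none
Why: γ-Alkylation of a β-keto ester dianion, whose terminal carbanion is the more nucleophilic site.

Step 3
Reactants: 5 methyl 7-methyl-3-oxooct-6-enoate; 3 methyl 2-methoxy-5-methylhex-4-enoate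
Product: 6 methyl 6-methoxy-9-methyl-4-(3-methylbut-2-en-1-yl)-3,5-dioxodec-8-enoate (mixture of diastereomers and enol forms)
Conditions: 5 (2.2 equiv), LiN(iPr)2 (4.4 equiv), THF, 0 °C; then 3, −78 to 0 °C; 1 M HCl quench
Reagents that add atoms: none
Why: Claisen-type acylation of the dianion of 5 at its γ-carbon by ester 3, the excess dianion taking up the acidic proton of the β,δ-diketo ester, and the two stereocenters of 6 being of no consequence because one becomes sp2 in the next step and the ether carbon stays racemic.

Step 4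
Reactants: 6 methyl 6-methoxy-9-methyl-4-(3-methylbut-2-en-1-yl)-3,5-dioxodec-8-enoate
Product: 7 4-hydroxy-6-(1-methoxy-4-methylpent-3-en-1-yl)-5-(3-methylbut-2-en-1-yl)-2H-pyran-2-one (racemic)
Conditions: DBU (1.1 equiv), toluene, 90 °C; then 1 M HCl
Reagents that add atoms: none
Why: Base-mediated enol lactonisation of a 3,5-diketo ester to the 4-hydroxy-2-pyrone with loss of methanol, under non-acidic conditions that spare both prenyl olefins.

Step 5
Reactants: 7 4-hydroxy-6-(1-methoxy-4-methylpent-3-en-1-yl)-5-(3-methylbut-2-en-1-yl)-2H-pyran-2-one; 8 3-phenylpropanoic acid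
Product: 10 4-hydroxy-6-(1-methoxy-4-methylpent-3-en-1-yl)-5-(3-methylbut-2-en-1-yl)-3-(3-phenylpropanoyl)-2H-pyran-2-one (racemic), via 4-O-acyl pyrone ester 9 (not isolated)
Conditions: DCC (1.1 equiv), DMAP (0.3 equiv), toluene, rt then 80 °C
Reagents that add atoms: none
Why: Steglich esterification of the 4-hydroxyl followed in the same flask by DMAP-mediated O-to-C acyl migration (Fries-type) to C3, the only unsubstituted nucleophilic ring carbon, with the chelated 3-acyl-4-hydroxypyrone as the thermodynamic sink.

Step 6
Reactants: 10 4-hydroxy-6-(1-methoxy-4-methylpent-3-en-1-yl)-5-(3-methylbut-2-en-1-yl)-3-(3-phenylpropanoyl)-2H-pyran-2-one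
Product: 11 4-methoxy-6-(1-methoxy-4-methylpent-3-en-1-yl)-5-(3-methylbut-2-en-1-yl)-3-(3-phenylpropanoyl)-2H-pyran-2-one (racemic)
Conditions: Me2SO4 (1.5 equiv), K2CO3, acetone, 56 °C
Reagents that add atoms: dimethyl sulfate, COS(=O)(=O)OC
Why: O-Methylation of the acidic chelated enol by a hard methylating agent should give the 4-methoxy-2-pyrone, since C3 is fully substituted and the side-chain center is untouched.

Step 7
Reactants: 11 4-methoxy-6-(1-methoxy-4-methylpent-3-en-1-yl)-5-(3-methylbut-2-en-1-yl)-3-(3-phenylpropanoyl)-2H-pyran-2-one (racemic)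
Product: 13 (6S)-5-hydroxy-3,6-dimethoxy-4,6-bis(3-methylbut-2-en-1-yl)-2-(3-phenylpropanoyl)cyclohexa-2,4-dien-1-one, via ring-opened acyl triazolium enolate 12 (not isolated)
Conditions: cis-2-mesityl-5a,10b-dihydro-4H,6H-indeno[2,1-b][1,2,4]triazolo[4,3-d][1,4]oxazin-2-ium chloride (20 mol %, enantiomer as required for the (S) series), DBU (1.2 equiv), 4 Å molecular sieves, THF, rt; then aq. citric acid
Reagents that add atoms: none
Why: Proposed new method: the triazolylidene adds to the lactone carbonyl C2 of 11 and expels the C6 enolate to give zwitterion 12; DBU and its conjugate acid then relay a proton from C1 to C5, which turns the racemic C1–H center into a planar C6=C1 enolate, and this carbon attacks the acyl azolium C2, after which loss of the carbene and enolisation give 13. The closest known reaction types are the alkoxide-mediated conversion of 4-methoxy-6-alkyl-2-pyrones into phloroglucinol ethers, the carbene-catalysed fragmentation and recombination of α,β-unsaturated enol esters, and enantioselective Steglich-type O-to-C acyl transfer. The carbocycle (C1 to C6) closes by a favoured 6-(enolendo)-exo-trig attack on the acyl azolium, which is geometrically possible because the cis C3=C4 double bond inherited from the pyrone holds C2 and C5 on the same side. The C1 stereocenter is set by the aminoindanol-derived triazolium, which is covalently bound to the very carbon that C1 attacks and so distinguishes the two enolate faces in a compact cyclic transition state; since both enantiomers of 11 pass through the same planar enolate, the step is stereoconvergent. It needs carbon over oxygen acylation and attack on the acyl azolium in preference to the 3-acyl ketone: O-acylation only re-forms 11 for another pass, the aldol adduct with the ketone is reversible, attack from C5 would give a four-membered ring, and deprotonation of the acidic enol 13 by DBU makes the C-acylation irreversible.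

Step 8
Reactants: 13 (6S)-5-hydroxy-3,6-dimethoxy-4,6-bis(3-methylbut-2-en-1-yl)-2-(3-phenylpropanoyl)cyclohexa-2,4-dien-1-one
Product: 14 (6S)-3,5-dihydroxy-6-methoxy-4,6-bis(3-methylbut-2-en-1-yl)-2-(3-phenylpropanoyl)cyclohexa-2,4-dien-1-one (CNP0319461.1)
Conditions: LiCl (5 equiv), DMSO, 120 °C; then dilute HCl
Reagents that add atoms: none
Why: SN2 attack of chloride on the methyl group of the C4 vinylogous ester (Krapcho-type dealkylation) releases the stabilised triketone enolate, whereas the tertiary methyl ether at C1 offers no such leaving group and the quaternary C1 cannot epimerise.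

**Compound list**

1 | methyl methoxyacetate | COCC(=O)OC | starting material
2 | prenyl bromide (1-bromo-3-methylbut-2-ene) | CC(C)=CCBr | starting material
3 | methyl 2-methoxy-5-methylhex-4-enoate (racemic) | COC(CC=C(C)C)C(=O)OC | intermediate
4 | methyl acetoacetate | CC(=O)CC(=O)OC | starting material
5 | methyl 7-methyl-3-oxooct-6-enoate | COC(=O)CC(=O)CCC=C(C)C | intermediate
6 | methyl 6-methoxy-9-methyl-4-(3-methylbut-2-en-1-yl)-3,5-dioxodec-8-enoate (diastereomer mixture) | COC(=O)CC(=O)C(CC=C(C)C)C(=O)C(OC)CC=C(C)C | intermediate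
7 | 4-hydroxy-6-(1-methoxy-4-methylpent-3-en-1-yl)-5-(3-methylbut-2-en-1-yl)-2H-pyran-2-one (racemic) | COC(CC=C(C)C)C1=C(CC=C(C)C)C(O)=CC(=O)O1 | intermediate
8 | 3-phenylpropanoic acid | O=C(O)CCc1ccccc1 | starting material
9 | 6-(1-methoxy-4-methylpent-3-en-1-yl)-5-(3-methylbut-2-en-1-yl)-2-oxo-2H-pyran-4-yl 3-phenylpropanoate (racemic; formed in the flask, not isolated) | COC(CC=C(C)C)C1=C(CC=C(C)C)C(OC(=O)CCc2ccccc2)=CC(=O)O1 | intermediate
10 | 4-hydroxy-6-(1-methoxy-4-methylpent-3-en-1-yl)-5-(3-methylbut-2-en-1-yl)-3-(3-phenylpropanoyl)-2H-pyran-2-one (racemic) | COC(CC=C(C)C)C1=C(CC=C(C)C)C(O)=C(C(=O)CCc2ccccc2)C(=O)O1 | intermediate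
11 | 4-methoxy-6-(1-methoxy-4-methylpent-3-en-1-yl)-5-(3-methylbut-2-en-1-yl)-3-(3-phenylpropanoyl)-2H-pyran-2-one (racemic) | COC(CC=C(C)C)C1=C(CC=C(C)C)C(OC)=C(C(=O)CCc2ccccc2)C(=O)O1 | intermediate
12 | ring-opened acyl triazolium enolate: zwitterion in which the former lactone carbon C2 of 11 is a ketone bound to C3 of the cis-fused 2-mesityl triazolium (one enantiomer, its configuration not encoded in the SMILES) and the former ring oxygen is the C6 enolate; double-bond geometry as in the pyrone, C1 still racemic (formed in the flask, not isolated) | [O-]/C(C(OC)CC=C(C)C)=C(CC=C(C)C)\C(OC)=C(/C(=O)c1n2c(n[n+]1-c1c(C)cc(C)cc1C)COC1Cc3ccccc3C21)C(=O)CCc1ccccc1 | intermediate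
13 | (6S)-5-hydroxy-3,6-dimethoxy-4,6-bis(3-methylbut-2-en-1-yl)-2-(3-phenylpropanoyl)cyclohexa-2,4-dien-1-one | CO[C@]1(CC=C(C)C)C(=O)C(C(=O)CCc2ccccc2)=C(OC)C(CC=C(C)C)=C1O | intermediate
14 | (6S)-3,5-dihydroxy-6-methoxy-4,6-bis(3-methylbut-2-en-1-yl)-2-(3-phenylpropanoyl)cyclohexa-2,4-dien-1-one (CNP0319461.1) | CO[C@]1(CC=C(C)C)C(=O)C(C(=O)CCc2ccccc2)=C(O)C(CC=C(C)C)=C1O | target

**Count and risks**

Total step count: 8. Longest linear sequence: 7 steps (4 → 5 → 6 → 7 → 10 → 11 → 13 → 14); step 1 supplies the second branch.

Steps most likely to fail: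

1. Step 7. The carbene may be consumed by conjugate addition at the doubly activated C4 instead of opening the lactone. The proton relay from C5 to C1 may be too slow, so that the opened intermediate only recloses through oxygen. Facial selectivity at the planar C1 enolate may be poor. Fallback by known chemistry, setting out from 11: NaOMe in MeOH at 65 °C should open the lactone to methyl 3,6-dimethoxy-9-methyl-4-(3-methylbut-2-en-1-yl)-5-oxo-2-(3-phenylpropanoyl)deca-2,8-dienoate F1, which is not isolated and should close by Dieckmann-type condensation, with loss of methanol, to racemic 5-hydroxy-3,6-dimethoxy-4,6-bis(3-methylbut-2-en-1-yl)-2-(3-phenylpropanoyl)cyclohexa-2,4-dien-1-one F2. Preparative chromatography on a chiral stationary phase (amylose tris(3,5-dimethylphenylcarbamate)) would then separate the (6S)-enantiomer, which is 13, from (6R)-5-hydroxy-3,6-dimethoxy-4,6-bis(3-methylbut-2-en-1-yl)-2-(3-phenylpropanoyl)cyclohexa-2,4-dien-1-one F3. The route is rejoined at 13.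

2. Step 3. The dianion may deprotonate the α-alkoxy ester instead of adding to it, and acylation at the already substituted γ-carbon may stall. Fallback setting out from 3: reduction with iBu2AlH (CH2Cl2, −78 °C) should give 2-methoxy-5-methylhex-4-enal F4. Aldol addition of the dianion of 5 (LiN(iPr)2, THF, −78 °C) should give methyl 5-hydroxy-6-methoxy-9-methyl-4-(3-methylbut-2-en-1-yl)-3-oxodec-8-enoate F5. Oxidation with Dess–Martin periodinane (CH2Cl2, rt) returns to the route at 6.

3. Step 8. Chloride may remove the vinylogous ester methyl only at a temperature where retro-Claisen ring cleavage or incomplete dealkylation intervenes. Fallback setting out from 10, with a change of the O4 group: allyl bromide and K2CO3 in acetone should give 4-(prop-2-en-1-yloxy)-6-(1-methoxy-4-methylpent-3-en-1-yl)-5-(3-methylbut-2-en-1-yl)-3-(3-phenylpropanoyl)-2H-pyran-2-one F6. The conditions of step 7 applied to it should give (6S)-5-hydroxy-6-methoxy-4,6-bis(3-methylbut-2-en-1-yl)-2-(3-phenylpropanoyl)-3-(prop-2-en-1-yloxy)cyclohexa-2,4-dien-1-one F7. Pd(PPh3)4 (zerovalent palladium) and morpholine in THF at rt then remove the allyl group (Tsuji–Trost deallylation) and return to the route at 14.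

Further compounds
F1 | step 7 | methyl 3,6-dimethoxy-9-methyl-4-(3-methylbut-2-en-1-yl)-5-oxo-2-(3-phenylpropanoyl)deca-2,8-dienoate | COC(=O)C(C(=O)CCc1ccccc1)=C(OC)C(CC=C(C)C)C(=O)C(OC)CC=C(C)C
F2 | step 7 | racemic 5-hydroxy-3,6-dimethoxy-4,6-bis(3-methylbut-2-en-1-yl)-2-(3-phenylpropanoyl)cyclohexa-2,4-dien-1-one | COC1(CC=C(C)C)C(=O)C(C(=O)CCc2ccccc2)=C(OC)C(CC=C(C)C)=C1O
F3 | step 7 | (6R)-5-hydroxy-3,6-dimethoxy-4,6-bis(3-methylbut-2-en-1-yl)-2-(3-phenylpropanoyl)cyclohexa-2,4-dien-1-one | CO[C@@]1(CC=C(C)C)C(=O)C(C(=O)CCc2ccccc2)=C(OC)C(CC=C(C)C)=C1O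
F4 | step 3 | 2-methoxy-5-methylhex-4-enal (racemic) | COC(C=O)CC=C(C)C
F5 | step 3 | methyl 5-hydroxy-6-methoxy-9-methyl-4-(3-methylbut-2-en-1-yl)-3-oxodec-8-enoate (diastereomer mixture) | COC(=O)CC(=O)C(CC=C(C)C)C(O)C(OC)CC=C(C)C
F6 | step 8 | 4-(prop-2-en-1-yloxy)-6-(1-methoxy-4-methylpent-3-en-1-yl)-5-(3-methylbut-2-en-1-yl)-3-(3-phenylpropanoyl)-2H-pyran-2-one (racemic) | COC(CC=C(C)C)C1=C(CC=C(C)C)C(OCC=C)=C(C(=O)CCc2ccccc2)C(=O)O1
F7 | step 8 | (6S)-5-hydroxy-6-methoxy-4,6-bis(3-methylbut-2-en-1-yl)-2-(3-phenylpropanoyl)-3-(prop-2-en-1-yloxy)cyclohexa-2,4-dien-1-one | CO[C@]1(CC=C(C)C)C(=O)C(C(=O)CCc2ccccc2)=C(OCC=C)C(CC=C(C)C)=C1O
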